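**Plan**

Numbering: C1 and C5 are the ring-fusion carbons, C2–C4 complete the cyclopentene (C4 carries CH3), C6 (OH), C7 (side chain), C8, C9 (OH) and C10 (=CH2) complete the seven-membered ring; the side chain is C11 (CHCH3), C12 and C13 (OAc), C14=C15. β is the face of H-5.

- Retrosynthesis: the side chain is cut at C12–C13 and C14=C15 (alkoxyallylboration, cross-metathesis); then C8–C9 and C10–C1 are cut together.
- Enabling feature: C9–C10(=CH2) is a two-carbon unit lying between C8 and the ring-fusion carbon C1, and C1 is next to C2 of the five-membered ring. With a temporary C2 ketone and a temporary C1–C8 bond, the seven-membered ring contracts to a bicyclo[3.3.0]oct-1(8)-en-2-one (rings A and B) and the two-carbon unit becomes allene.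
- Forward: ring A (keto ester) and a lactone are joined by an aldol (C6–C7); aldol condensation closes ring B (C1=C8); allene [2+2] photocycloaddition; hydroxylation at C9 on the cyclobutane; ketyl fragmentation of C1–C8 opens ring B plus cyclobutane to the seven-membered ring.
- The C2 ketone is then used to install C4–CH3 and C3=C4 and is removed; the side chain is completed, acetylated and the silyl ethers are cleaved.
- Stereochemistry: C5 and C11 come from the two building blocks; C6/C7 from the anti aldol of the lactone enolate; C9 from exo hydroxylation of the cyclobutane; C1 from protonation/equilibration to the trans ring fusion; C12/C13 from the isopinocampheyl allylborane.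

Key step: step 8

Remark: 1 and 4 are taken as commercially available single enantiomers; the C4 centre of 19 and the C2 centre of 21 and 22 are transient and their configuration has no consequence.

**Step 1**
Reactants: 1 methyl (R)-3-oxocyclopentane-1-carboxylate
Product: 2 methyl (R)-1,4-dioxaspiro[4.4]nonane-7-carboxylate
Conditions: HOCH2CH2OH, TsOH·H2O (cat.), benzene, reflux, Dean–Stark
Reagents that add atoms: ethylene glycol, OCCO
Why: Acid-catalysed ketalisation masks the future C2 ketone before hydride and enolate chemistry, and the ester α-centre (future C5) is not enolised under these conditions.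

**Step 2**
Reactants: 2 methyl (R)-1,4-dioxaspiro[4.4]nonane-7-carboxylate
Product: 3 (R)-1,4-dioxaspiro[4.4]nonane-7-carbaldehyde
Conditions: i-Bu2AlH, CH2Cl2, −78 °C; aqueous potassium sodium tartrate
Reagents that add atoms: none
Why: Low-temperature partial reduction of the ester with DIBAL-H should stop at the aluminium hemiacetal and give the aldehyde, which is used crude so that C5 is not epimerised.

**Step 3**
Reactants: 3 (R)-1,4-dioxaspiro[4.4]nonane-7-carbaldehyde; 4 (R)-4-methyldihydrofuran-2(3H)-one
Product: 5 (3S,4R)-3-[(S)-hydroxy[(7R)-1,4-dioxaspiro[4.4]nonan-7-yl]methyl]-4-methyldihydrofuran-2(3H)-one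
Conditions: 4, LiN(i-Pr)2, THF, −78 °C; then 3, −78 °C; aqueous NH4Cl
Reagents that add atoms: none
Why: Aldol addition of the ring-locked (E)-lithium enolate through a Zimmerman–Traxler chair should give the anti aldol, with the enolate reacting on the face opposite the C11 methyl group, so that C7 (trans to C11–CH3) and C6 (anti to C7) are both set by the lactone stereocentre.

**Step 4**
Reactants: 5 anti aldol lactone
Product: 6 dihydroxy Weinreb amide (ring-opened 5: C8 N-methoxy-N-methylamide; free C6–OH and C12–OH)
Conditions: MeNH(OMe)·HCl, AlMe3, CH2Cl2, 0 → 23 °C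
Reagents that add atoms: N,O-dimethylhydroxylamine hydrochloride, CNOC.Cl
Why: Weinreb aminolysis of the γ-lactone with the aluminium amide opens the ring and frees the C12 hydroxyl, so that it can be protected before the C8 aldehyde is unveiled; a free C12–OH would later close onto the enone by oxa-Michael addition.

**Step 5**
Reactants: 6 dihydroxy Weinreb amide
Product: 7 6,12-bis(tert-butyldimethylsilyl) ether of 6
Conditions: t-BuMe2SiOTf, 2,6-lutidine, CH2Cl2, −78 → 0 °C
Reagents that add atoms: tert-butyldimethylsilyl trifluoromethanesulfonate, CC(C)(C)[Si](C)(C)OS(=O)(=O)C(F)(F)F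
Why: Standard silylation protects the secondary C6 and the primary C12 hydroxyl as TBS ethers in one operation.

**Step 6**
Reactants: 7 bis-TBS Weinreb amide
Product: 8 C8 aldehyde (6,12-bis-OTBS; ring-A ketal intact)
Conditions: i-Bu2AlH, THF, −78 °C; aqueous potassium sodium tartrate
Reagents that add atoms: none
Why: Reduction of a Weinreb amide with DIBAL-H stops at the chelated hemiaminal and should release the aldehyde on work-up without epimerising C7.

**Step 7**
Reactants: 8 C8 aldehyde
Product: 10 bicyclo[3.3.0]oct-1(8)-en-2-one (rings A and B; C2=O; C1=C8; 6β-OTBS; 7β-CH(CH3)CH2OTBS), via keto aldehyde 9 (not isolated)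
Conditions: PPTS, acetone–H2O, 40 °C; then TsOH·H2O (cat.), benzene, 50 °C
Reagents that add atoms: water, O
Why: Acid-catalysed ketal hydrolysis frees the C2 ketone, whose enol (C1) then closes ring B on the C8 aldehyde in an intramolecular aldol condensation; the competing aldehyde-enol mode can only give a reversible bridged aldol.

**Step 8**
Reactants: 10 bicyclic enone; 11 propadiene (allene)
Product: 12 tricyclic photoadduct (cyclobutane C1–C8–C9–C10 on the β face; C10=CH2; C2=O)
Conditions: hν (medium-pressure Hg lamp, uranium-glass filter, λ > 340 nm), 11 (excess), CH2Cl2, −78 °C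
Reagents that add atoms: none
Why: The triplet excited state of the 2-alkylidene cyclopentanone chromophore (C2=O, C1=C8) adds to ground-state allene stepwise through a 1,4-biradical and forms the C10–C1 and C9–C8 bonds in one operation. The closest known reaction type is the head-to-head enone–allene [2+2] photocycloaddition that gives β,γ-unsaturated ketones. The only ring closed is the cyclobutane C1–C8–C9–C10, by radical recombination in a [2+2] mode, cis-fused to ring B. The new quaternary centre C1 is fixed by ring strain, because rings A and B must stay cis-fused, so C10 enters on the convex face syn to H-5; C8 is fixed by the necessarily cis-fused four-membered ring, so C9 enters on the same face. The step needs head-to-head regioselectivity (central allene carbon to the α-carbon C1), which is the intrinsic preference of allene with cyclic enones; it needs no chemoselectivity because the enone is the only chromophore and no other alkene is present, and the long-wavelength filter protects the β,γ-unsaturated ketone product from secondary photoreactions. The approach is cis to the C7 side chain and may be slow, but both new stereocentres are erased or reset after fragmentation, and the β-disposed cyclobutane is what exposes the exo C9–H in the next step.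

**Step 9**
Reactants: 12 tricyclic photoadduct
Product: 13 9-hydroxy photoadduct (exo 9-OH on the cyclobutane)
Conditions: SeO2 (cat.), t-BuOOH, CH2Cl2, 0 → 23 °C
Reagents that add atoms: selenium dioxide, O=[Se]=O; tert-butyl hydroperoxide, CC(C)(C)OO
Why: The SeO2 allylic hydroxylation (ene reaction, then [2,3]-sigmatropic shift) can only take hydrogen from C9 because C1 is quaternary, and oxygen should be delivered to the exo face of the cyclobutane, away from ring B and the C7 side chain, which gives the C9 configuration of the target.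

**Step 10**
Reactants: 13 9-hydroxy photoadduct
Product: 15 trans-fused hydroazulen-2-one (9α-OH; 10-methylene; 6β-OTBS; 12-OTBS), via cis-fused C1 epimer 14 (not isolated)
Conditions: SmI2, HMPA, t-BuOH, THF, −78 → −20 °C; then DBU (cat.), CH2Cl2, 0 °C
Reagents that add atoms: none
Why: Single-electron reduction of the C2 ketone gives a ketyl whose β-scission cleaves the strained C1–C8 bond (cleavage of C1–C10 would give a vinyl radical); the C8 radical is reduced and protonated, the samarium dienolate is protonated at C1, and C1 (α to the ketone) is equilibrated by DBU to the trans-fused 2,3-trans cyclopentanone, which is expected to be the more stable epimer.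

**Step 11**
Reactants: 15 trans-fused hydroazulen-2-one
Product: 16 9-O-TBS ether of 15 (6,9,12-tris-OTBS ketone)
Conditions: t-BuMe2SiCl, imidazole, DMF, 40 °C
Reagents that add atoms: tert-butyldimethylsilyl chloride, CC(C)(C)[Si](C)(C)Cl
Why: Routine silylation of the secondary allylic C9 hydroxyl under conditions that do not enolise the ketone.

**Step 12**
Reactants: 16 tris-TBS ketone
Product: 18 cyclopentenone (C2=O; C3=C4), via C2 silyl enol ether 17 (not isolated)
Conditions: LiN(i-Pr)2, Me3SiCl, THF, −78 °C; then Pd(OAc)2, MeCN, 23 °C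
Reagents that add atoms: none
Why: Kinetic deprotonation with in situ silylation should take the less hindered C3 methylene instead of the tertiary C1–H, and Saegusa–Ito oxidation of the silyl enol ether then gives the enone.

**Step 13**
Reactants: 18 cyclopentenone
Product: 20 4-methylcyclopentenone (C2=O; C3=C4; 4-CH3), via 4-methyl silyl enol ether 19 (not isolated)
Conditions: Me2CuLi (from MeLi, CuI), Me3SiCl, THF, −78 °C; then Pd(OAc)2, MeCN, 23 °C
Reagents that add atoms: lithium dimethylcuprate, [Li+].C[Cu-]C
Why: Silyl-chloride-accelerated cuprate conjugate addition places the methyl group on C4 and gives a regiodefined silyl enol ether, and a second Saegusa–Ito oxidation restores the C3=C4 double bond, now carrying the methyl group.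

**Step 14**
Reactants: 20 4-methylcyclopentenone
Product: 21 allylic alcohol (C2–OH; C3=C4)
Conditions: NaBH4, CeCl3·7H2O, MeOH, −40 °C
Reagents that add atoms: none
Why: Luche 1,2-reduction of the enone gives the allylic alcohol, with hydride expected anti to the C1 substituent (the C2 configuration is of no consequence).

**Step 15**
Reactants: 21 allylic alcohol
Product: 23 tris-TBS ether having the complete ring A (C2H2; C3=C4; 4-CH3), via allylic methyl carbonate 22 (not isolated)
Conditions: ClCO2Me, pyridine, CH2Cl2, 0 °C; then Pd(PPh3)4 (cat.), LiBHEt3, THF, 0 → 23 °C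
Reagents that add atoms: none
Why: In this Tsuji–Trost-type hydrogenolysis, zerovalent palladium ionises the allylic carbonate to a π-allyl complex, which should take hydride at the less hindered secondary terminus C2 and leave the trisubstituted C3=C4 double bond.

**Step 16**
Reactants: 23 tris-TBS ether
Product: 24 primary alcohol (C12–OH; 6,9-bis-OTBS)
Conditions: HF·pyridine, pyridine, THF, 0 °C
Reagents that add atoms: none
Why: Under buffered HF·pyridine at low temperature the primary TBS ether is cleaved much faster than the two hindered secondary ones.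

**Step 17**
Reactants: 24 primary alcohol
Product: 25 C12 aldehyde
Conditions: Dess–Martin periodinane, NaHCO3, CH2Cl2, 0 → 23 °C
Reagents that add atoms: none
Why: Buffered Dess–Martin oxidation gives the α-branched aldehyde without epimerising C11 (used directly).

**Step 18**
Reactants: 25 C12 aldehyde; 26 allyl 4-methoxybenzyl ether
Product: 27 homoallylic alcohol (12S-OH; 13S-OPMB; terminal vinyl)
Conditions: 26, s-BuLi, THF, −78 °C; (+)-Ipc2BOMe; BF3·OEt2; then 25, −78 °C; NaOH, H2O2
Reagents that add atoms: none
Why: In this Brown γ-alkoxyallylboration, the chair transition state of the (Z)-γ-alkoxyallyl borane gives the syn 1,2-diol monoether, and the isopinocampheyl groups from (+)-Ipc2BOMe direct attack to the re face of the aldehyde, setting C12 (S) and C13 (S) under reagent control.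

**Step 19**
Reactants: 27 homoallylic alcohol; 28 2-methylbut-2-ene
Product: 29 cross-metathesis product (C14=C15(CH3)2; 13-OPMB; 12-OH)
Conditions: 28 (excess), second-generation Grubbs catalyst RuCl2(=CHPh)(H2IMes)(PCy3), CH2Cl2, 40 °C
Reagents that add atoms: none
Why: Olefin cross-metathesis with 2-methylbut-2-ene converts the terminal vinyl group into the 2-methylprop-1-enyl group, while the 1,1-disubstituted exocyclic alkene and the trisubstituted ring alkene are too hindered to react.

**Step 20**
Reactants: 29 cross-metathesis product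
Product: 30 12,13-diol (6,9-bis-OTBS)
Conditions: DDQ, CH2Cl2–aqueous buffer (pH 7), 0 °C
Reagents that add atoms: none
Why: Oxidative cleavage of the p-methoxybenzyl ether by DDQ in the presence of water frees the C13 hydroxyl without affecting silyl ethers or alkenes.

**Step 21**
Reactants: 30 12,13-diol
Product: 31 12,13-diacetate (6,9-bis-OTBS)
Conditions: Ac2O, pyridine, DMAP, CH2Cl2, 23 °C
Reagents that add atoms: acetic anhydride, CC(=O)OC(C)=O
Why: DMAP-catalysed acylation esterifies both free secondary hydroxyls while C6 and C9 remain silylated.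

**Step 22**
Reactants: 31 12,13-diacetate
Product: 32 target, (1R,5S,6R,7S,9R,11R,12S,13S)-6,9-dihydroxy 12,13-diacetate
Conditions: HF·pyridine, pyridine, THF, 0 → 23 °C
Reagents that add atoms: none
Why: Buffered fluoride cleavage of the two secondary TBS ethers should give the target without acetate migration or ionisation of the allylic acetate.

**Compound list**

1 | methyl (R)-3-oxocyclopentane-1-carboxylate | COC(=O)[C@H]1CC(=O)CC1 | starting material
2 | methyl (R)-1,4-dioxaspiro[4.4]nonane-7-carboxylate | COC(=O)[C@H]1CC2(CC1)OCCO2 | intermediate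
3 | (R)-1,4-dioxaspiro[4.4]nonane-7-carbaldehyde | O=C[C@H]1CC2(CC1)OCCO2 | intermediate
4 | (R)-4-methyldihydrofuran-2(3H)-one | O=C1C[C@@H](C)CO1 | starting material
5 | (3S,4R)-3-[(S)-hydroxy[(7R)-1,4-dioxaspiro[4.4]nonan-7-yl]methyl]-4-methyldihydrofuran-2(3H)-one | O=C1OC[C@H](C)[C@H]1[C@@H](O)[C@H]1CC2(CC1)OCCO2 | intermediate
6 | dihydroxy Weinreb amide (ring-opened 5) | CON(C)C(=O)[C@@H]([C@@H](C)CO)[C@@H](O)[C@H]1CC2(CC1)OCCO2 | intermediate
7 | 6,12-bis-TBS ether of 6 | CON(C)C(=O)[C@@H]([C@@H](C)CO[Si](C)(C)C(C)(C)C)[C@@H](O[Si](C)(C)C(C)(C)C)[C@H]1CC2(CC1)OCCO2 | intermediate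
8 | C8 aldehyde, ketal intact | O=C[C@@H]([C@@H](C)CO[Si](C)(C)C(C)(C)C)[C@@H](O[Si](C)(C)C(C)(C)C)[C@H]1CC2(CC1)OCCO2 | intermediate
9 | keto aldehyde | O=C[C@@H]([C@@H](C)CO[Si](C)(C)C(C)(C)C)[C@@H](O[Si](C)(C)C(C)(C)C)[C@H]1CC(=O)CC1 | intermediate
10 | bicyclo[3.3.0]oct-1(8)-en-2-one, 6β-OTBS, 7β-CH(CH3)CH2OTBS | CC(C)(C)[Si](C)(C)OC[C@H](C)[C@@H]1C=C2C(=O)CC[C@H]2[C@@H]1O[Si](C)(C)C(C)(C)C | intermediate
11 | propadiene (allene) | C=C=C | starting material
12 | tricyclic photoadduct, methylenecyclobutane on the β face | CC(C)(C)[Si](C)(C)OC[C@H](C)[C@@H]1[C@@H]2CC(=C)[C@@]23C(=O)CC[C@H]3[C@@H]1O[Si](C)(C)C(C)(C)C | intermediate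
13 | 9-hydroxy photoadduct (exo OH) | CC(C)(C)[Si](C)(C)OC[C@H](C)[C@@H]1[C@@H]2[C@@H](O)C(=C)[C@@]23C(=O)CC[C@H]3[C@@H]1O[Si](C)(C)C(C)(C)C | intermediate
14 | cis-fused C1 epimer of 15 | C=C1[C@H](O)C[C@@H]([C@@H](C)CO[Si](C)(C)C(C)(C)C)[C@@H](O[Si](C)(C)C(C)(C)C)[C@@H]2CCC(=O)[C@H]12 | intermediate
15 | trans-fused hydroazulen-2-one, 9α-OH, 10-methylene | C=C1[C@H](O)C[C@@H]([C@@H](C)CO[Si](C)(C)C(C)(C)C)[C@@H](O[Si](C)(C)C(C)(C)C)[C@@H]2CCC(=O)[C@@H]12 | intermediate
16 | 6,9,12-tris-TBS ketone | C=C1[C@H](O[Si](C)(C)C(C)(C)C)C[C@@H]([C@@H](C)CO[Si](C)(C)C(C)(C)C)[C@@H](O[Si](C)(C)C(C)(C)C)[C@@H]2CCC(=O)[C@@H]12 | intermediate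
17 | C2 trimethylsilyl enol ether (C2=C3) | C=C1[C@H](O[Si](C)(C)C(C)(C)C)C[C@@H]([C@@H](C)CO[Si](C)(C)C(C)(C)C)[C@@H](O[Si](C)(C)C(C)(C)C)[C@@H]2CC=C(O[Si](C)(C)C)[C@@H]12 | intermediate
18 | cyclopentenone (C2=O, C3=C4) | C=C1[C@H](O[Si](C)(C)C(C)(C)C)C[C@@H]([C@@H](C)CO[Si](C)(C)C(C)(C)C)[C@@H](O[Si](C)(C)C(C)(C)C)[C@@H]2C=CC(=O)[C@@H]12 | intermediate
19 | 4-methyl C2 trimethylsilyl enol ether | C=C1[C@H](O[Si](C)(C)C(C)(C)C)C[C@@H]([C@@H](C)CO[Si](C)(C)C(C)(C)C)[C@@H](O[Si](C)(C)C(C)(C)C)[C@@H]2[C@@H](C)C=C(O[Si](C)(C)C)[C@@H]12 | intermediate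
20 | 4-methylcyclopentenone (C2=O, C3=C4) | C=C1[C@H](O[Si](C)(C)C(C)(C)C)C[C@@H]([C@@H](C)CO[Si](C)(C)C(C)(C)C)[C@@H](O[Si](C)(C)C(C)(C)C)[C@@H]2C(C)=CC(=O)[C@@H]12 | intermediate
21 | allylic alcohol (C2–OH) | C=C1[C@H](O[Si](C)(C)C(C)(C)C)C[C@@H]([C@@H](C)CO[Si](C)(C)C(C)(C)C)[C@@H](O[Si](C)(C)C(C)(C)C)[C@@H]2C(C)=C[C@@H](O)[C@@H]12 | intermediate
22 | allylic methyl carbonate | C=C1[C@H](O[Si](C)(C)C(C)(C)C)C[C@@H]([C@@H](C)CO[Si](C)(C)C(C)(C)C)[C@@H](O[Si](C)(C)C(C)(C)C)[C@@H]2C(C)=C[C@@H](OC(=O)OC)[C@@H]12 | intermediate
23 | tris-TBS ether with complete ring A | C=C1[C@H](O[Si](C)(C)C(C)(C)C)C[C@@H]([C@@H](C)CO[Si](C)(C)C(C)(C)C)[C@@H](O[Si](C)(C)C(C)(C)C)[C@@H]2C(C)=CC[C@@H]12 | intermediate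
24 | primary alcohol (C12–OH) | C=C1[C@H](O[Si](C)(C)C(C)(C)C)C[C@@H]([C@@H](C)CO)[C@@H](O[Si](C)(C)C(C)(C)C)[C@@H]2C(C)=CC[C@@H]12 | intermediate
25 | C12 aldehyde | C=C1[C@H](O[Si](C)(C)C(C)(C)C)C[C@@H]([C@@H](C)C=O)[C@@H](O[Si](C)(C)C(C)(C)C)[C@@H]2C(C)=CC[C@@H]12 | intermediate
26 | allyl 4-methoxybenzyl ether | COc1ccc(COCC=C)cc1 | starting material
27 | homoallylic alcohol (12S-OH, 13S-OPMB, vinyl) | C=C1[C@H](O[Si](C)(C)C(C)(C)C)C[C@@H]([C@@H](C)[C@H](O)[C@H](C=C)OCc3ccc(OC)cc3)[C@@H](O[Si](C)(C)C(C)(C)C)[C@@H]2C(C)=CC[C@@H]12 | intermediate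
28 | 2-methylbut-2-ene | CC=C(C)C | starting material
29 | cross-metathesis product | C=C1[C@H](O[Si](C)(C)C(C)(C)C)C[C@@H]([C@@H](C)[C@H](O)[C@H](C=C(C)C)OCc3ccc(OC)cc3)[C@@H](O[Si](C)(C)C(C)(C)C)[C@@H]2C(C)=CC[C@@H]12 | intermediate
30 | 12,13-diol | C=C1[C@H](O[Si](C)(C)C(C)(C)C)C[C@@H]([C@@H](C)[C@H](O)[C@H](C=C(C)C)O)[C@@H](O[Si](C)(C)C(C)(C)C)[C@@H]2C(C)=CC[C@@H]12 | intermediate
31 | 12,13-diacetate, 6,9-bis-OTBS | C=C1[C@H](O[Si](C)(C)C(C)(C)C)C[C@@H]([C@@H](C)[C@H](OC(C)=O)[C@H](C=C(C)C)OC(C)=O)[C@@H](O[Si](C)(C)C(C)(C)C)[C@@H]2C(C)=CC[C@@H]12 | intermediate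
32 | target | C=C1[C@H](O)C[C@@H]([C@@H](C)[C@H](OC(C)=O)[C@H](C=C(C)C)OC(C)=O)[C@@H](O)[C@@H]2C(C)=CC[C@@H]12 | target

**Totals**

Total step count: 22. Longest linear sequence: 22 steps (1 → 32); 4, 11, 26 and 28 enter as purchased reagents.

**Steps most likely to fail**

1. Step 10. After electron transfer, the C8 carbanion may expel the neighbouring C9 hydroxyl instead of being protonated. During the C1 equilibration the exocyclic double bond may also migrate into conjugation with the ketone, or the cis-fused epimer may persist (it could be held as a hemiketal with the 9-OH). Fallback, from 12 back to 15: the order of oxidation and fragmentation is reversed. Photoadduct 12, which has no oxygen at C9, is fragmented with SmI2/HMPA/t-BuOH and equilibrated at C1 to give the 9-deoxy trans-fused ketone F1. Allylic hydroxylation of F1 with SeO2/t-BuOOH then takes the C9 methylene in preference to the tertiary, ketone-deactivated C1–H, with oxygen expected on the α face away from the C7 side chain, and gives 15. If the trans ring fusion is still incomplete, the equilibration can be repeated on 16, where the hydroxyl is silylated.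

2. Step 3. The lithium lactone enolate may give poor anti/syn selectivity, and the chair transition state may be mismatched with the α-branched aldehyde. Fallback, from 2 and 4 back to 5: the C6 centre is set by ketone reduction instead of by the aldol. The lithium enolate of 4 (2 equiv) is acylated with ester 2 (crossed Claisen condensation) to give the β-keto lactone F2, whose C7 centre settles trans to the C11 methyl group. Non-chelating Felkin-type reduction with KBEt3H at −78 °C should then give the anti alcohol 5.

3. Step 15. Hydride may be delivered to the tertiary terminus of the π-allyl palladium complex, or the complex may eliminate to a cyclopentadiene. Fallback, from 21 back to 23: the deoxygenation is done by a radical route that does not pass through a metal allyl. Alcohol 21 is converted with PhOC(S)Cl/pyridine into the O-phenyl thionocarbonate F3. Barton–McCombie reduction (Bu3SnH, AIBN, toluene, 80 °C) generates the allylic radical, which should abstract hydrogen at the less hindered C2 and give the trisubstituted alkene 23.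

**Further compounds**

F1 | step 10 | 9-deoxy trans-fused hydroazulen-2-one (10-methylene, 6,12-bis-OTBS) | C=C1CC[C@@H]([C@@H](C)CO[Si](C)(C)C(C)(C)C)[C@@H](O[Si](C)(C)C(C)(C)C)[C@@H]2CCC(=O)[C@@H]12
F2 | step 3 | β-keto lactone, (3S,4R)-3-[(7R)-1,4-dioxaspiro[4.4]nonane-7-carbonyl]-4-methyldihydrofuran-2(3H)-one | O=C1OC[C@H](C)[C@H]1C(=O)[C@H]1CC2(CC1)OCCO2
F3 | step 15 | O-phenyl thionocarbonate of 21 | C=C1[C@H](O[Si](C)(C)C(C)(C)C)C[C@@H]([C@@H](C)CO[Si](C)(C)C(C)(C)C)[C@@H](O[Si](C)(C)C(C)(C)C)[C@@H]2C(C)=C[C@@H](OC(=S)Oc3ccccc3)[C@@H]12
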